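**Retrosynthetic overview**
1. Locants as in variabilin: furan C1–C4, chain C5–C20, lactone O–C21(=C20)–C22H=C23(C25H2OH)–C24(=O). C20=C21 (E) comes from anti-elimination of an unlike 20-hydroxy-21-H butenolide; C20–C21 comes from a vinylogous aldol of a 2-silyloxyfuran with the C1–C20 aldehyde 14.
2. C21–C22 and C23–C24 are made in one thermal step: intramolecular [4+2] of a 5-silyloxyoxazole with propargyl alcohol carried on the same silicon, then loss of acetonitrile from the 7-oxa-2-azanorbornadiene (ring made from a larger bicycle by extrusion).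
3. Enabling feature: the lactone ring is a 2-oxyfuran at the butenolide oxidation level. Its C21–O–C24 unit is the C2–O1–C5 unit of an oxazole, C22=C23–C25H2–O is propargyl alcohol, and O25 lies 1,3 to the oxygen on C24. One silicon atom therefore bridges both oxygens in a temporary six-membered ring, later releases the furanolate and finally protects O25.
4. Aldehyde 14 comes from two B-alkyl Suzuki couplings (C6–C7 from an E-vinyl iodide, C13–C15 from a Z-vinyl iodide); C18 comes from an Evans alkylation.
5. Ring order: the furan is bought; oxazole and dioxasilinane are temporary; the lactone ring is the only ring made (step 12), and its exocyclic alkene follows in step 13.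

Key step: step 12

Remark: the SMILES is read as 7E, 12Z, 18R and 20E (C18 cis to C22–H and trans to the ring oxygen, the less stable alkylidene geometry); the route is built for exactly this isomer.

**Route**

Step 1
Reactants: 1 pent-4-yn-1-ol
Product: 2 (E)-5-iodo-4-methylpent-4-en-1-ol
Conditions: Me3Al, Cp2ZrCl2 (25 mol%), CH2Cl2, 0 °C to rt; then I2, THF, −30 °C
Reagents that add atoms: trimethylaluminium, C[Al](C)C; iodine, II
Why: Negishi zirconium-catalysed methylalumination adds CH3 and Al syn across the terminal alkyne with Al at the terminus, and iodinolysis with retention gives the E-iodide that fixes the C7=C8 geometry.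

Step 2
Reactants: 3 furan-3-carbaldehyde
Product: 4 furan-3-ylethene (3-vinylfuran)
Conditions: [Ph3PCH3]Br, KOtBu, Et2O, 0 °C to rt; distilled and kept as a cold solution
Reagents that add atoms: methyltriphenylphosphonium bromide, C[P+](c1ccccc1)(c1ccccc1)c1ccccc1.[Br-]
Why: Wittig methylenation of an aromatic aldehyde is reliable and the furan is inert to the ylide.

Step 3
Reactants: 4 furan-3-ylethene; 2 (E)-5-iodo-4-methylpent-4-en-1-ol
Product: 6 (E)-7-(furan-3-yl)-4-methylhept-4-en-1-ol, via alkylborane 5 (not isolated)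
Conditions: 9-BBN, THF, 0 °C to rt; then 2, Pd(dppf)Cl2 (5 mol%), AsPh3, Cs2CO3, DMF–H2O, rt
Reagents that add atoms: 9-BBN, [H]B1C2CCCC1CCC2 (its boron stays only in 5)
Why: anti-Markovnikov hydroboration of the styrene-like alkene followed by B-alkyl Suzuki–Miyaura coupling joins C6 to C7 with retention of the E geometry, and the free hydroxyl is tolerated.

Step 4
Reactants: 6 (E)-7-(furan-3-yl)-4-methylhept-4-en-1-ol
Product: 7 (E)-7-(furan-3-yl)-4-methylhept-4-enal
Conditions: Dess–Martin periodinane, pyridine, CH2Cl2, 0 °C to rt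
Reagents that add atoms: none
Why: Dess–Martin oxidation stops at the aldehyde and leaves the furan and the trisubstituted alkene untouched.

Step 5
Reactants: 7 (E)-7-(furan-3-yl)-4-methylhept-4-enal
Product: 8 (2Z,6E)-9-(furan-3-yl)-2-iodo-6-methylnona-2,6-diene
Conditions: [Ph3PEt]I, n-BuLi, THF, rt; I2, −78 °C; NaN(SiMe3)2, −20 °C; then 7, −78 to −20 °C
Reagents that add atoms: ethyltriphenylphosphonium iodide, CC[P+](c1ccccc1)(c1ccccc1)c1ccccc1.[I-]; iodine, II
Why: Stork–Zhao-type Wittig olefination with the α-iodo ylide is kinetically controlled at low temperature and places iodine cis to the chain (Z), which fixes the later C12=C13 geometry.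

Step 6
Reactants: 9 (S)-4-benzyl-3-propanoyl-1,3-oxazolidin-2-one
Product: 10 (S)-4-benzyl-3-[(R)-2-methylpent-4-enoyl]-1,3-oxazolidin-2-one
Conditions: NaN(SiMe3)2, THF, −78 °C; allyl iodide, −78 to −45 °C
Reagents that add atoms: allyl iodide, C=CCI
Why: Evans alkylation, in which the chelated Z-enolate is attacked on the face opposite the benzyl group, sets the future C18 stereocentre as R.

Step 7
Reactants: 10 (S)-4-benzyl-3-[(R)-2-methylpent-4-enoyl]-1,3-oxazolidin-2-one
Product: 11 (R)-2-methylpent-4-en-1-ol
Conditions: LiBH4, H2O (1 equiv), Et2O, 0 °C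
Reagents that add atoms: none
Why: reductive cleavage of the imide with LiBH4 releases the primary alcohol without touching the stereocentre, and the auxiliary is recovered.

Step 8
Reactants: 11 (R)-2-methylpent-4-en-1-ol; 8 (2Z,6E)-9-(furan-3-yl)-2-iodo-6-methylnona-2,6-diene
Product: 13 (2R,6Z,10E)-13-(furan-3-yl)-2,6,10-trimethyltrideca-6,10-dien-1-ol, via bis-borane 12 (not isolated)
Conditions: 9-BBN (2.3 equiv), THF, 0 °C to rt; then 8, Pd(dppf)Cl2 (5 mol%), AsPh3, Cs2CO3, DMF–H2O, rt
Reagents that add atoms: 9-BBN, [H]B1C2CCCC1CCC2 (its boron stays only in 12)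
Why: 9-BBN masks the hydroxyl as its borinate and hydroborates the terminal alkene at C15, and B-alkyl Suzuki–Miyaura coupling replaces iodine with retention, so C15 ends cis to C11 (12Z) while C18 is untouched.

Step 9
Reactants: 13 (2R,6Z,10E)-13-(furan-3-yl)-2,6,10-trimethyltrideca-6,10-dien-1-ol
Product: 14 (2R,6Z,10E)-13-(furan-3-yl)-2,6,10-trimethyltrideca-6,10-dienal
Conditions: Dess–Martin periodinane, pyridine, CH2Cl2, 0 °C; used at once
Reagents that add atoms: none
Why: buffered Dess–Martin oxidation gives the α-branched aldehyde without enolisation, so C18 should stay R.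

Step 10
Reactants: 15 di-tert-butylsilanediyl bis(trifluoromethanesulfonate); 16 prop-2-yn-1-ol
Product: 17 di-tert-butyl(prop-2-yn-1-yloxy)silyl trifluoromethanesulfonate
Conditions: 2,6-lutidine (1.0 equiv), CH2Cl2, −78 to 0 °C; used as its solution
Reagents that add atoms: none
Why: nucleophilic substitution at silicon stops after one exchange, because the remaining Si–OTf is less electrophilic and shielded by the two tert-butyl groups.

Step 11
Reactants: 18 N-formyl-DL-alanine; 17 di-tert-butyl(prop-2-yn-1-yloxy)silyl trifluoromethanesulfonate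
Product: 20 silyloxyoxazole 5-{[di-tert-butyl(prop-2-yn-1-yloxy)silyl]oxy}-4-methyl-1,3-oxazole, via azlactone 19 (not isolated)
Conditions: DCC, CH2Cl2, 0 °C, filtered; then 17, Et3N, −78 to 0 °C; pentane, filtered, concentrated under argon
Reagents that add atoms: none
Why: carbodiimide cyclodehydration of the N-formyl amino acid gives the azlactone, and its aromatic enol form is trapped on oxygen by the hard silyl triflate (O-silylation of azlactones to 5-silyloxyoxazoles); the alanine stereocentre is lost and irrelevant.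

Step 12
Reactants: 20 silyloxyoxazole 5-{[di-tert-butyl(prop-2-yn-1-yloxy)silyl]oxy}-4-methyl-1,3-oxazole; 14 (2R,6Z,10E)-13-(furan-3-yl)-2,6,10-trimethyltrideca-6,10-dienal
Product: 24 (5R)-3-{[(di-tert-butylfluorosilyl)oxy]methyl}-5-[(1S,2R,6Z,10E)-13-(furan-3-yl)-1-hydroxy-2,6,10-trimethyltrideca-6,10-dien-1-yl]furan-2(5H)-one, via cycloadduct 21 (not isolated), via fused silyloxyfuran 22 (not isolated), via furanolate salt 23 (not isolated)
Conditions: 20 alone, PhMe (0.02 M), 2,6-di-tert-butylpyridine (5 mol%), 160 °C, sealed tube; then THF, 14, −78 °C, (Me2N)3S[Me3SiF2] (1.05 equiv); AcOH, −78 °C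
Reagents that add atoms: tris(dimethylamino)sulfonium difluorotrimethylsilicate, CN(C)[S+](N(C)C)N(C)C.C[Si-](C)(C)(F)F
Why: Proposed new method: on heating, the electron-rich 5-silyloxyoxazole acts as a 2-azadiene and the tethered, unactivated terminal alkyne adds across oxazole C2 and C5 (intramolecular [4+2]), after which the strained 7-oxa-2-azanorbornadiene 21 loses acetonitrile by retro-[4+2] and leaves the aromatic 2-silyloxyfuran 22, so that C21–C22 and C23–C24 are made in one thermal event. The closest known reaction type is the intramolecular oxazole–alkyne Diels–Alder/retro-Diels–Alder furan synthesis of alkynyl 5-alkoxyoxazoles, together with silicon-tethered Diels–Alder reactions and the diene chemistry of 5-silyloxyoxazoles, but a cycloaddition through an O–Si–O tether on a 5-silyloxyoxazole has not been described. The future lactone ring is closed as a furan by cycloaddition and cycloreversion, and the four-atom O–Si–O–CH2 tether closes the temporary six-membered dioxasilinane in the fused (type 1) mode. Regiochemistry is fixed by the tether, which lets only the internal alkyne carbon reach the oxygen-bearing oxazole C5, so CH2O ends on C23 next to the carbonyl carbon; chemoselectivity is trivial because 14 with its alkenes is added only after cooling, and the two tert-butyl groups favour the reactive rotamer. In the same flask fluoride cleaves the Si–O(furan) bond and the free furanolate 23 adds through C21 to 14 in a vinylogous aldol reaction (precedent: fluoride-mediated additions of 2-silyloxyfurans to aldehydes), whose open antiperiplanar transition state should favour the unlike (erythro) relation of C20 and C21. The facial course with respect to C18 (Felkin addition expected, drawn) does not matter, because both unlike isomers give the same alkene in step 13, and the silicon stays on O25 as a fluorosilyl ether that protects the primary alcohol.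

Step 13
Reactants: 24 (5R)-3-{[(di-tert-butylfluorosilyl)oxy]methyl}-5-[(1S,2R,6Z,10E)-13-(furan-3-yl)-1-hydroxy-2,6,10-trimethyltrideca-6,10-dien-1-yl]furan-2(5H)-one
Product: 26 (5E)-3-{[(di-tert-butylfluorosilyl)oxy]methyl}-5-[(2R,6Z,10E)-13-(furan-3-yl)-2,6,10-trimethyltrideca-6,10-dien-1-ylidene]furan-2(5H)-one, via triflate 25 (not isolated)
Conditions: Tf2O (1.3 equiv), pyridine (6 equiv), CH2Cl2, −78 to 0 °C, in the dark
Reagents that add atoms: trifluoromethanesulfonic anhydride, O=S(=O)(OS(=O)(=O)C(F)(F)F)C(F)(F)F (its atoms stay only in 25)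
Why: the secondary triflate undergoes stereospecific E2 anti-elimination of H21 and triflate with pyridine (the known β-elimination route from γ-(α-hydroxyalkyl)butenolides), and in the unlike isomer the antiperiplanar arrangement places C18 on the side of C22, which gives the E-alkylidene and destroys the two auxiliary stereocentres.

Step 14
Reactants: 26 (5E)-3-{[(di-tert-butylfluorosilyl)oxy]methyl}-5-[(2R,6Z,10E)-13-(furan-3-yl)-2,6,10-trimethyltrideca-6,10-dien-1-ylidene]furan-2(5H)-one
Product: 27 (5E)-5-[(2R,6Z,10E)-13-(furan-3-yl)-2,6,10-trimethyltrideca-6,10-dien-1-ylidene]-3-(hydroxymethyl)furan-2(5H)-one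
Conditions: HF·pyridine, pyridine, THF, 0 °C, in the dark
Reagents that add atoms: none
Why: fluoride-assisted Si–O cleavage under buffered, mildly acidic conditions frees the primary alcohol and spares the base- and light-sensitive E-alkylidenebutenolide and the furan.

**Compound list**
1 | pent-4-yn-1-ol | C#CCCCO | starting material
2 | (E)-5-iodo-4-methylpent-4-en-1-ol | C/C(=C\I)CCCO | intermediate
3 | furan-3-carbaldehyde | O=Cc1ccoc1 | starting material
4 | furan-3-ylethene (3-vinylfuran) | C=Cc1ccoc1 | intermediate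
5 | B-[2-(furan-3-yl)ethyl]-9-borabicyclo[3.3.1]nonane | B1(CCc2ccoc2)C2CCCC1CCC2 | intermediate
6 | (E)-7-(furan-3-yl)-4-methylhept-4-en-1-ol | C/C(=C\CCc1ccoc1)CCCO | intermediate
7 | (E)-7-(furan-3-yl)-4-methylhept-4-enal | C/C(=C\CCc1ccoc1)CCC=O | intermediate
8 | (2Z,6E)-9-(furan-3-yl)-2-iodo-6-methylnona-2,6-diene | C/C(=C\CCc1ccoc1)CC/C=C(/C)I | intermediate
9 | (S)-4-benzyl-3-propanoyl-1,3-oxazolidin-2-one | CCC(=O)N1[C@@H](Cc2ccccc2)COC1=O | starting material
10 | (S)-4-benzyl-3-[(R)-2-methylpent-4-enoyl]-1,3-oxazolidin-2-one | C=CC[C@@H](C)C(=O)N1[C@@H](Cc2ccccc2)COC1=O | intermediate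
11 | (R)-2-methylpent-4-en-1-ol | C=CC[C@@H](C)CO | intermediate
12 | (R)-9-{5-[(9-borabicyclo[3.3.1]nonan-9-yl)oxy]-4-methylpentyl}-9-borabicyclo[3.3.1]nonane | B1(CCC[C@@H](C)COB2C3CCCC2CCC3)C2CCCC1CCC2 | intermediate
13 | (2R,6Z,10E)-13-(furan-3-yl)-2,6,10-trimethyltrideca-6,10-dien-1-ol | C/C(=C/CC/C(C)=C/CCc1ccoc1)CCC[C@@H](C)CO | intermediate
14 | (2R,6Z,10E)-13-(furan-3-yl)-2,6,10-trimethyltrideca-6,10-dienal | C/C(=C/CC/C(C)=C/CCc1ccoc1)CCC[C@@H](C)C=O | intermediate
15 | di-tert-butylsilanediyl bis(trifluoromethanesulfonate) | CC(C)(C)[Si](OS(=O)(=O)C(F)(F)F)(OS(=O)(=O)C(F)(F)F)C(C)(C)C | starting material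
16 | prop-2-yn-1-ol | C#CCO | starting material
17 | di-tert-butyl(prop-2-yn-1-yloxy)silyl trifluoromethanesulfonate | CC(C)(C)[Si](OCC#C)(OS(=O)(=O)C(F)(F)F)C(C)(C)C | intermediate
18 | N-formyl-DL-alanine (racemic) | CC(NC=O)C(=O)O | starting material
19 | azlactone 4-methyl-1,3-oxazol-5(4H)-one (racemic) | CC1N=COC1=O | intermediate
20 | silyloxyoxazole 5-{[di-tert-butyl(prop-2-yn-1-yloxy)silyl]oxy}-4-methyl-1,3-oxazole | Cc1ncoc1O[Si](OCC#C)(C(C)(C)C)C(C)(C)C | intermediate
21 | cycloadduct: 3-methyl-7-oxa-2-azabicyclo[2.2.1]hepta-2,5-diene fused through C4 and C5 to a 2,2-di-tert-butyl-1,3,2-dioxasilinane (racemic) | CC1=NC2C=C3CO[Si](C(C)(C)C)(C(C)(C)C)OC13O2 | intermediate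
22 | fused silyloxyfuran 2,2-di-tert-butyl-4H-furo[2,3-d][1,3,2]dioxasiline | CC(C)(C)[Si]1(C(C)(C)C)OCc2ccoc2O1 | intermediate
23 | tris(dimethylamino)sulfonium 3-{[(di-tert-butylfluorosilyl)oxy]methyl}furan-2-olate | CC(C)(C)[Si](F)(OCc1ccoc1[O-])C(C)(C)C.CN(C)[S+](N(C)C)N(C)C | intermediate
24 | (5R)-3-{[(di-tert-butylfluorosilyl)oxy]methyl}-5-[(1S,2R,6Z,10E)-13-(furan-3-yl)-1-hydroxy-2,6,10-trimethyltrideca-6,10-dien-1-yl]furan-2(5H)-one (Felkin unlike isomer drawn; the (5S,1R) unlike isomer is carried along) | CC(C)(C)[Si](F)(OCC1=C[C@@H](OC1=O)[C@@H](O)[C@H](C)CCC/C(C)=C\CC/C(C)=C/CCc1ccoc1)C(C)(C)C | intermediate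
25 | C20 trifluoromethanesulfonate of 24 | CC(C)(C)[Si](F)(OCC1=C[C@@H](OC1=O)[C@@H](OS(=O)(=O)C(F)(F)F)[C@H](C)CCC/C(C)=C\CC/C(C)=C/CCc1ccoc1)C(C)(C)C | intermediate
26 | (5E)-3-{[(di-tert-butylfluorosilyl)oxy]methyl}-5-[(2R,6Z,10E)-13-(furan-3-yl)-2,6,10-trimethyltrideca-6,10-dien-1-ylidene]furan-2(5H)-one | C/C(=C/CC/C(C)=C/CCc1ccoc1)CCC[C@@H](C)/C=C1\C=C(CO[Si](F)(C(C)(C)C)C(C)(C)C)C(=O)O1 | intermediate
27 | (5E)-5-[(2R,6Z,10E)-13-(furan-3-yl)-2,6,10-trimethyltrideca-6,10-dien-1-ylidene]-3-(hydroxymethyl)furan-2(5H)-one | C/C(=C/CC/C(C)=C/CCc1ccoc1)CCC[C@@H](C)/C=C1\C=C(CO)C(=O)O1 | target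

**Count and risks**
Total step count: 14. Longest linear sequence: 9 steps (1, 3, 4, 5, 8, 9, 12, 13, 14).

Most likely to fail:

Step 12 (proposed new method). Thermal decomposition of the silyloxyoxazole (O-to-C silyl migration, oligomerisation) may outrun the intramolecular cycloaddition, and retro-aldol equilibration of the free alkoxide may erode the unlike selectivity. The fallback uses only known chemistry, sets out from 15 and comes back at 22. Commercial furan-3-ylmethanol is lithiated at C2 through its alkoxide (n-BuLi, 2.2 equiv, THF, 0 °C) and C-silylated (Me3SiCl, 1 equiv) to [2-(trimethylsilyl)furan-3-yl]methanol F1. Peracetic acid (NaOAc, CH2Cl2, 0 °C) oxidises the 2-silylfuran to 3-(hydroxymethyl)furan-2(5H)-one F2, the known silylfuran-to-butenolide oxidation. Then 15 and Et3N (CH2Cl2, −78 to 0 °C) silylate the primary hydroxyl and the lactone enol of F2 (ordinary silyl triflate enol silylation) and give 22, which is taken on with fluoride, 14 and AcOH as in step 12.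

Step 13. Elimination through the dienolate (E1cB), or epimerisation at C21 before the triflate leaves, would erode the E geometry towards the more stable Z-alkene. The fallback changes the mechanism from anti to syn, sets out from 22 and 14 and comes back at 26. Under Mukaiyama conditions (BF3·OEt2, CH2Cl2, −78 °C) the vinylogous aldol addition is expected to favour the like (threo) adduct (5S)-3-{[(di-tert-butylfluorosilyl)oxy]methyl}-5-[(1S,2R,6Z,10E)-13-(furan-3-yl)-1-hydroxy-2,6,10-trimethyltrideca-6,10-dien-1-yl]furan-2(5H)-one F3, which is also the by-product of step 12. Burgess reagent (PhMe, 50 °C) converts it into the triethylammonium sulfamate of F3, F4, which undergoes thermal syn-elimination (Ei) of H21 and the C20 oxygen. From the like isomer the syn course places C18 cis to C22 and gives 26.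

Step 11. Self-condensation of the 2-unsubstituted azlactone and silylation at C4 instead of oxygen may prevent clean formation of 20. The fallback replaces 18–20 by the known intermolecular form of the same disconnection, sets out from 15 and comes back at 22. Commercial 5-ethoxy-4-methyl-1,3-oxazole and methyl propiolate (PhMe, 110 °C) combine in a Diels–Alder reaction to methyl 4-ethoxy-3-methyl-7-oxa-2-azabicyclo[2.2.1]hepta-2,5-diene-5-carboxylate F5, with the ester next to the ethoxy-bearing bridgehead as the polarisation of both partners demands. F5 loses acetonitrile to give methyl 2-ethoxyfuran-3-carboxylate F6. Reduction with i-Bu2AlH (CH2Cl2, −78 °C) gives (2-ethoxyfuran-3-yl)methanol F7, and dilute aqueous oxalic acid (THF, 0 °C) hydrolyses the 2-ethoxyfuran to 3-(hydroxymethyl)furan-2(5H)-one F2. Then 15 and Et3N give 22 as above.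

**Further compounds**
F1 | step 12 | [2-(trimethylsilyl)furan-3-yl]methanol | C[Si](C)(C)c1occc1CO
F2 | step 12 | 3-(hydroxymethyl)furan-2(5H)-one | O=C1OCC=C1CO
F3 | step 13 | (5S)-3-{[(di-tert-butylfluorosilyl)oxy]methyl}-5-[(1S,2R,6Z,10E)-13-(furan-3-yl)-1-hydroxy-2,6,10-trimethyltrideca-6,10-dien-1-yl]furan-2(5H)-one | CC(C)(C)[Si](F)(OCC1=C[C@H](OC1=O)[C@@H](O)[C@H](C)CCC/C(C)=C\CC/C(C)=C/CCc1ccoc1)C(C)(C)C
F4 | step 13 | triethylammonium N-(methoxycarbonyl)sulfamate ester of F3 at O20 | CC(C)(C)[Si](F)(OCC1=C[C@H](OC1=O)[C@@H](OS(=O)(=O)[N-]C(=O)OC)[C@H](C)CCC/C(C)=C\CC/C(C)=C/CCc1ccoc1)C(C)(C)C.CC[NH+](CC)CC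
F5 | step 11 | methyl 4-ethoxy-3-methyl-7-oxa-2-azabicyclo[2.2.1]hepta-2,5-diene-5-carboxylate (racemic) | CCOC12OC(N=C1C)C=C2C(=O)OC
F6 | step 11 | methyl 2-ethoxyfuran-3-carboxylate | CCOc1occc1C(=O)OC
F7 | step 11 | (2-ethoxyfuran-3-yl)methanol | CCOc1occc1CO
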